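**Retrosynthetic overview**
1. Structural feature: the only ring is the oxolane O1–C2–C3–C4–C5, with an aryl group on C2, a one-carbon arm (C9H2OH) on C3 and an arylmethyl arm (CbH2–aryl) on C4. Read outward from C3, it is the sum of propargyl alcohol (O1–C5–C4–Cb), an arylidene malonate (C2–C3–C9) and an aryl iodide (the aryl group on Cb).
2. Endgame: remove O–Si and O–benzyl. C4 is set by hydrogenating a Z-4-benzylidene oxolane on the face away from the C3 arm. C9H2OH comes from an ester, and C3–H from dealkoxycarbonylation of a 3,3-diester (2,3-trans).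
3. Key disconnection: O1–C2, C3–C4 and Cb–aryl are made in one palladium-catalysed three-component operation, which forms the ring and sets C2 under ligand control.
4. Building blocks: the acceptor comes from 3,4,5-trimethoxybenzaldehyde and diethyl malonate. The aryl iodide comes from 2-methoxyphenol by para-iodination and O-benzylation.

Key step: step 4

**Remarks**
- Route numbering throughout: O1, C2 (trimethoxyphenyl), C3 (C9 arm), C4 (Cb arm), C5. The target is 2R,3S,4S in this numbering (2,3-trans, 3,4-cis).
- The sense of induction of the bisphosphine cannot be predicted. A test run settles the choice of DTBM-SEGPHOS enantiomer.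
- C2 is 2S in 10 and 2R from 11 on. C3 is 3R in 11 and 3S from 12 on. Only the CIP ranking of the neighbours changes; no bond at these centres is touched.

**Step 1**
Reactants: 1 3,4,5-trimethoxybenzaldehyde; 2 diethyl malonate
Product: 3 diethyl 2-[(3,4,5-trimethoxyphenyl)methylidene]propanedioate
Conditions: piperidine (cat.), AcOH (cat.), toluene, reflux, Dean–Stark trap
Reagents that add atoms: none
Why: Knoevenagel condensation of a non-enolisable aromatic aldehyde with a malonate, driven by azeotropic removal of water; no stereocentre is formed and the two ester groups are identical, so no alkene isomers arise.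

**Step 2**
Reactants: 4 2-methoxyphenol
Product: 5 4-iodo-2-methoxyphenol
Conditions: N-iodosuccinimide, TsOH·H2O (cat.), MeCN, 0 °C → rt
Reagents that add atoms: N-iodosuccinimide, O=C1CCC(=O)N1I
Why: Electrophilic aromatic iodination in which the free hydroxyl is the stronger director and its open para position is less crowded than the ortho one, so iodine should enter para to OH.

**Step 3**
Reactants: 5 4-iodo-2-methoxyphenol
Product: 6 1-(benzyloxy)-4-iodo-2-methoxybenzene
Conditions: BnBr, K2CO3, DMF, rt
Reagents that add atoms: benzyl bromide, BrCc1ccccc1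
Why: Williamson ether synthesis on a phenoxide, which masks the acidic phenol for the basic key step with a group that leaves later in the hydrogenation flask.

**Step 4**
Reactants: 7 prop-2-yn-1-ol; 3 diethyl 2-[(3,4,5-trimethoxyphenyl)methylidene]propanedioate; 6 1-(benzyloxy)-4-iodo-2-methoxybenzene
Product: 10 diethyl (2S,4Z)-4-{[4-(benzyloxy)-3-methoxyphenyl]methylidene}-2-(3,4,5-trimethoxyphenyl)oxolane-3,3-dicarboxylate, via potassium prop-2-yn-1-olate 8 (not isolated), via potassium malonate oxa-Michael adduct 9 (not isolated)
Conditions: 7, KOtBu (1.0 equiv), THF, 0 °C; then 3, 6, Pd(dba)2 (5 mol %), DTBM-SEGPHOS (6 mol %) of the sense that gives the 2S diester, THF–DMSO, 25–40 °C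
Reagents that add atoms: none
Why: Proposed new method: alkoxide 8 adds reversibly to the doubly activated alkene of 3 (oxa-Michael, O1–C2) to give the racemic, interconverting malonate anion 9, while zerovalent palladium inserts into the C–I bond of 6 and the resulting bisphosphine-bound divalent arylpalladium iodide binds the alkyne of 9 after iodide dissociation in the polar medium. C3 of the malonate then attacks the internal alkyne carbon C4 on the side away from the metal, which closes the oxolane in a 5-exo-dig mode (C3–C4), and reductive elimination from the alkenyl(aryl)palladium joins Cb to the aryl carbon with retention and regenerates zerovalent palladium. The closest known reaction type is the racemic palladium-mediated three-component coupling of propargyl alkoxides, alkylidene malonates and aryl halides, and the ability of a DTBM-SEGPHOS-bound divalent palladium–alkyne complex to impose asymmetry on the 5-exo-dig attack of a 1,3-dicarbonyl carbon has its nearest analogy in enantioselective Conia-ene cyclisations. C2, the only new stereocentre, is controlled by the chiral ligand through a dynamic kinetic resolution: the enantiomer of 9 that fits the ligand pocket with its C2 aryl group pseudo-equatorial in the envelope-like transition state closes faster, the other one drains back through retro-oxa-Michael addition (made easy by the electron-rich trimethoxyphenyl group, which stabilises 3), and 10 cannot reopen because C3 is then quaternary. The Z geometry (new aryl group cis to C5 and trans to C3) follows from anti attack followed by stereoretentive reductive elimination. The step needs chemoselectivity for ring closure over direct arylation of the terminal alkyne or of the malonate carbon and 5-exo over 6-endo regioselectivity, and both are secured by the short O1–C5 tether, which holds the soft carbanion within bonding distance of C4 of the coordinated alkyne.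

**Step 5**
Reactants: 10 diethyl (2S,4Z)-4-{[4-(benzyloxy)-3-methoxyphenyl]methylidene}-2-(3,4,5-trimethoxyphenyl)oxolane-3,3-dicarboxylate
Product: 11 ethyl (2R,3R,4Z)-4-{[4-(benzyloxy)-3-methoxyphenyl]methylidene}-2-(3,4,5-trimethoxyphenyl)oxolane-3-carboxylate (2,3-trans)
Conditions: LiCl, H2O (2–3 equiv), DMSO, 150 °C, reaction stopped at full conversion
Reagents that add atoms: none
Why: Krapcho dealkoxycarbonylation, in which chloride dealkylates one ethyl ester by SN2 attack, CO2 is lost and water protonates the extended ester enolate at C3 (the kinetic site for dienolates, so the styrene-type C4=Cb bond should stay), the doubly activated C3–H then equilibrates to the more stable 2,3-trans ester, and β-elimination of O1 is disfavoured as the reverse of a 5-endo-trig closure.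

**Step 6**
Reactants: 11 ethyl (2R,3R,4Z)-4-{[4-(benzyloxy)-3-methoxyphenyl]methylidene}-2-(3,4,5-trimethoxyphenyl)oxolane-3-carboxylate
Product: 12 [(2R,3S,4Z)-4-{[4-(benzyloxy)-3-methoxyphenyl]methylidene}-2-(3,4,5-trimethoxyphenyl)oxolan-3-yl]methanol
Conditions: LiAlH4, THF, −20 → 0 °C; then H2O, aq NaOH
Reagents that add atoms: none
Why: Hydride reduction of an ester to the primary alcohol, where carbonyl addition at low temperature should outrun deprotonation at C3, the alkene and the ethers are inert, and C3 is no longer epimerisable afterwards.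

**Step 7**
Reactants: 12 [(2R,3S,4Z)-4-{[4-(benzyloxy)-3-methoxyphenyl]methylidene}-2-(3,4,5-trimethoxyphenyl)oxolan-3-yl]methanol
Product: 13 {[(2R,3S,4Z)-4-{[4-(benzyloxy)-3-methoxyphenyl]methylidene}-2-(3,4,5-trimethoxyphenyl)oxolan-3-yl]methoxy}tri(propan-2-yl)silane
Conditions: iPr3SiCl, imidazole, DMF, rt
Reagents that add atoms: chlorotri(propan-2-yl)silane, CC(C)[Si](Cl)(C(C)C)C(C)C
Why: Imidazole-promoted silylation of a primary alcohol, which removes any hydroxyl-directing effect and places a large group on the carbon next to C4 as the steric screen for the hydrogenation.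

**Step 8**
Reactants: 13 {[(2R,3S,4Z)-4-{[4-(benzyloxy)-3-methoxyphenyl]methylidene}-2-(3,4,5-trimethoxyphenyl)oxolan-3-yl]methoxy}tri(propan-2-yl)silane
Product: 15 2-methoxy-4-{[(3S,4S,5R)-5-(3,4,5-trimethoxyphenyl)-4-({[tri(propan-2-yl)silyl]oxy}methyl)oxolan-3-yl]methyl}phenol (route numbering 2R,3S,4S), via saturated benzyl ether 14 (not isolated)
Conditions: H2 (1 atm), 10% Pd/C, EtOAc–EtOH, rt, stopped once the benzyl ether is consumed
Reagents that add atoms: none
Why: Heterogeneous syn hydrogenation of the trisubstituted styrene-type alkene should occur on the ring face away from the adjacent C3 silyloxymethyl arm (the pattern by which benzylidene lactone lignan precursors give cis products), so H enters C4 anti to that arm and the arylmethyl group ends cis to it (4S), after which hydrogenolysis cleaves the aryl benzyl ether.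

**Step 9**
Reactants: 15 2-methoxy-4-{[(3S,4S,5R)-5-(3,4,5-trimethoxyphenyl)-4-({[tri(propan-2-yl)silyl]oxy}methyl)oxolan-3-yl]methyl}phenol
Product: 16 4-{[(3S,4S,5R)-4-(hydroxymethyl)-5-(3,4,5-trimethoxyphenyl)oxolan-3-yl]methyl}-2-methoxyphenol (target; route numbering 2R,3S,4S)
Conditions: Bu4NF, AcOH (1:1), THF, 0 °C → rt
Reagents that add atoms: none
Why: Fluoride-induced cleavage of the silyl ether driven by the Si–F bond, with the acetic acid buffer keeping the phenol protonated and avoiding strongly acidic conditions that could ionise the electron-rich benzylic C2–O1 bond.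

**Compound list**
1 | 3,4,5-trimethoxybenzaldehyde | COc1cc(C=O)cc(OC)c1OC | starting material
2 | diethyl malonate | CCOC(=O)CC(=O)OCC | starting material
3 | diethyl 2-[(3,4,5-trimethoxyphenyl)methylidene]propanedioate | CCOC(=O)C(=Cc1cc(OC)c(OC)c(OC)c1)C(=O)OCC | intermediate
4 | 2-methoxyphenol | COc1ccccc1O | starting material
5 | 4-iodo-2-methoxyphenol | COc1cc(I)ccc1O | intermediate
6 | 1-(benzyloxy)-4-iodo-2-methoxybenzene | COc1cc(I)ccc1OCc1ccccc1 | intermediate
7 | prop-2-yn-1-ol | C#CCO | starting material
8 | potassium prop-2-yn-1-olate | [K+].[O-]CC#C | intermediate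
9 | potassium salt of the diethyl 2-[(prop-2-yn-1-yloxy)(3,4,5-trimethoxyphenyl)methyl]propanedioate carbanion (racemic, equilibrating) | CCOC(=O)[C-](C(=O)OCC)C(OCC#C)c1cc(OC)c(OC)c(OC)c1.[K+] | intermediate
10 | diethyl (2S,4Z)-4-{[4-(benzyloxy)-3-methoxyphenyl]methylidene}-2-(3,4,5-trimethoxyphenyl)oxolane-3,3-dicarboxylate | CCOC(=O)C1(C(=O)OCC)[C@H](c2cc(OC)c(OC)c(OC)c2)OC/C1=C\c3ccc(OCc4ccccc4)c(OC)c3 | intermediate
11 | ethyl (2R,3R,4Z)-4-{[4-(benzyloxy)-3-methoxyphenyl]methylidene}-2-(3,4,5-trimethoxyphenyl)oxolane-3-carboxylate | CCOC(=O)[C@H]1[C@H](c2cc(OC)c(OC)c(OC)c2)OC/C1=C\c3ccc(OCc4ccccc4)c(OC)c3 | intermediate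
12 | [(2R,3S,4Z)-4-{[4-(benzyloxy)-3-methoxyphenyl]methylidene}-2-(3,4,5-trimethoxyphenyl)oxolan-3-yl]methanol | OC[C@H]1[C@H](c2cc(OC)c(OC)c(OC)c2)OC/C1=C\c3ccc(OCc4ccccc4)c(OC)c3 | intermediate
13 | {[(2R,3S,4Z)-4-{[4-(benzyloxy)-3-methoxyphenyl]methylidene}-2-(3,4,5-trimethoxyphenyl)oxolan-3-yl]methoxy}tri(propan-2-yl)silane | CC(C)[Si](C(C)C)(C(C)C)OC[C@H]1[C@H](c2cc(OC)c(OC)c(OC)c2)OC/C1=C\c3ccc(OCc4ccccc4)c(OC)c3 | intermediate
14 | {[(2R,3S,4S)-4-{[4-(benzyloxy)-3-methoxyphenyl]methyl}-2-(3,4,5-trimethoxyphenyl)oxolan-3-yl]methoxy}tri(propan-2-yl)silane | COc1cc(C[C@@H]2CO[C@@H](c3cc(OC)c(OC)c(OC)c3)[C@@H]2CO[Si](C(C)C)(C(C)C)C(C)C)ccc1OCc4ccccc4 | intermediate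
15 | 2-methoxy-4-{[(3S,4S,5R)-5-(3,4,5-trimethoxyphenyl)-4-({[tri(propan-2-yl)silyl]oxy}methyl)oxolan-3-yl]methyl}phenol | COc1cc(C[C@@H]2CO[C@@H](c3cc(OC)c(OC)c(OC)c3)[C@@H]2CO[Si](C(C)C)(C(C)C)C(C)C)ccc1O | intermediate
16 | 4-{[(3S,4S,5R)-4-(hydroxymethyl)-5-(3,4,5-trimethoxyphenyl)oxolan-3-yl]methyl}-2-methoxyphenol | COc1cc(C[C@@H]2CO[C@@H](c3cc(OC)c(OC)c(OC)c3)[C@@H]2CO)ccc1O | target

**Step count**
Total step count: 9
Longest linear sequence: 8 steps (steps 2 to 9, from 2-methoxyphenol)

**Steps most likely to fail**

Step 4.
- What may go wrong: the C2 stereocentre of 9 lies on the far side of the alkyne from the metal, so the ligand may discriminate poorly between the two enantiomers. Retro-oxa-Michael exchange may be too slow relative to ring closure. Direct arylation of the terminal alkyne may compete.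
- Fallback (known chemistry): set out from 3, 6 and 7 and run the coupling in its established racemic form (KOtBu, Pd(dba)2, 1,2-bis(diphenylphosphino)ethane, THF–DMSO). This gives the racemic diester F1.
- F1 is resolved by preparative chromatography on an amylose tris(3,5-dimethylphenylcarbamate) phase with supercritical CO2–MeOH. The unwanted (2R)-enantiomer F2 is set aside, and the route is rejoined at 10.

Step 5.
- What may go wrong: on prolonged heating with basic salts, the C4=Cb double bond may migrate into conjugation with the ester, giving a 2,5-dihydrofuran that can then aromatise in air. Equilibration at C3 may also stay incomplete.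
- Fallback: set out from 10 and replace the hot dealkylative process by a two-stage hydrolysis and decarboxylation. One equivalent of KOH in aqueous EtOH should hydrolyse the less hindered ester, the one trans to the C2 aryl group. Acidification with HCl gives the malonic half-acid F3.
- F3 loses CO2 through the cyclic six-membered transition state in toluene at 90–110 °C under neutral conditions. Any 2,3-cis ester is brought to trans by a short, monitored exposure to catalytic DBU at room temperature. The route is rejoined at 11.

Step 8.
- What may go wrong: the C2 aryl group screens the face that must accept hydrogen, so facial selectivity may be poor. Palladium hydride may move the alkene into the ring as an enol ether. The allylic C5–O1 or benzylic C2–O1 bond may undergo hydrogenolysis.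
- Fallback: set out from 13 and replace substrate control on a metal surface by catalyst control in solution. The trisubstituted aryl alkene is hydrogenated with the cationic iridium phosphine–oxazoline complex [Ir(cod)(tBu-PHOX)][B(C6H3(CF3)2)4] (H2 50 bar, CH2Cl2, rt), using the ligand antipode that is matched with the substrate bias.
- This catalyst type neither cleaves C–O bonds nor removes the benzyl group, so 14 is isolated. The route is rejoined at 14, which a short Pd/C hydrogenolysis takes on to 15. This detour makes no compound outside the list (F0).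

**Further compounds**
F1 | step 4 | racemic diethyl (4Z)-4-{[4-(benzyloxy)-3-methoxyphenyl]methylidene}-2-(3,4,5-trimethoxyphenyl)oxolane-3,3-dicarboxylate | CCOC(=O)C1(C(=O)OCC)C(c2cc(OC)c(OC)c(OC)c2)OC/C1=C\c3ccc(OCc4ccccc4)c(OC)c3
F2 | step 4 | diethyl (2R,4Z)-4-{[4-(benzyloxy)-3-methoxyphenyl]methylidene}-2-(3,4,5-trimethoxyphenyl)oxolane-3,3-dicarboxylate | CCOC(=O)C1(C(=O)OCC)[C@@H](c2cc(OC)c(OC)c(OC)c2)OC/C1=C\c3ccc(OCc4ccccc4)c(OC)c3
F3 | step 5 | (2S,3S,4Z)-4-{[4-(benzyloxy)-3-methoxyphenyl]methylidene}-3-(ethoxycarbonyl)-2-(3,4,5-trimethoxyphenyl)oxolane-3-carboxylic acid | OC(=O)[C@@]1(C(=O)OCC)[C@H](c2cc(OC)c(OC)c(OC)c2)OC/C1=C\c3ccc(OCc4ccccc4)c(OC)c3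
F0 | step 8 | none | none
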